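If the target in the alpha flask grows the way a capacitor charges through a resistor, one time constant describes the run, and I can test that at the two ends of the run before I use it on the theta flask, which repeats the alpha charge and is asked for at 51 h.

all flasks: starting material 1.00 M
- alpha: coupling partner 1.00 M; free catalyst 0.00200 M
- zeta: coupling partner 1.00 M; free catalyst 0.00300 M
- delta: coupling partner 1.00 M; free catalyst 0.00200 M; target 0.500 M
- gamma: coupling partner 2.00 M; free catalyst 0.00200 M
- theta: coupling partner 1.00 M; free catalyst 0.00200 M; time 51 h

| alpha run: time / h | alpha run: [target] / M | zeta run: time / h | zeta run: [target] / M | delta run: time / h | delta run: [target] / M | gamma run: time / h | gamma run: [target] / M |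
|---|---|---|---|---|---|---|---|
| 0.97 | 0.068 | 0.97 | 0.093 | 0.97 | 0.567 | 0.97 | 0.113 |
| 2.9 | 0.194 | 2.9 | 0.262 | 2.9 | 0.689 | 2.9 | 0.302 |
| 5.6 | 0.335 | 5.6 | 0.447 | 5.6 | 0.836 | 5.6 | 0.522 |
| 8.9 | 0.474 | 8.9 | 0.613 | 8.9 | 0.972 | 8.9 | 0.723 |
| 13 | 0.612 | 13 | 0.750 | 13 | 1.113 | 13 | 0.889 |
| 17 | 0.705 | 17 | 0.836 | 17 | 1.206 | 17 | 0.962 |

(scatter of a reading: 0.003 M)

- Overall: starting material + coupling partner -> target, with free catalyst as catalyst.
- Constant volume, constant temperature.
- A reading of a species includes what of it is bound.
- "The second partner" is coupling partner.
- An order is taken over about fifteen percent of the charge, up and down.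

- order of the initial rate in [coupling partner], near the charge of the alpha run, the rate being that where two percent of its starting material are target
- order of the initial rate in [free catalyst], near the charge of the alpha run, the rate being that where two percent of its starting material are target
- target in the theta run at 51 h, as a share of the starting material charged

The last alpha reading gives 13.9 h for the alpha time constant, the time in which the unturned starting material falls by a factor of e. The first alpha reading gives 13.8 h, so the early stretch, where the target grows as time over that constant, and the late stretch, where the remainder decays, join on one apparent first-order curve.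

Does that constant follow the catalyst? The zeta flask, with 1.50 times the alpha catalyst, has made 0.262 M of target at 2.9 h against 0.194 M in the alpha flask, and the ratio of the two logarithms of the remainder at that reading gives me an order of 0.845, below one. The gamma flask, with twice the partner, has made 0.302 M at that same time, and the same comparison with the alpha flask gives me an order of 0.737 across that wide step, also below one.

With two partial orders, will the alpha constant hold for the theta flask? Its readings stop at a third of the time asked, so I commit to its holding: 51 h is 3.66 constants, the remainder is 2.57%, and the target comes to 97.4%.

The forecast, saying “no deactivation is visible”, gives 0.75, 0.88 and 97.3%, its catalyst order a little above my reading.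

The flask gives 0.77, 0.86 and 97.4%.

    free catalyst + starting material → catalyst-substrate complex (439.2 M⁻¹ h⁻¹)
    catalyst-substrate complex + coupling partner → loaded catalyst (44.28 M⁻¹ h⁻¹)
    loaded catalyst → target + free catalyst (148.3 h⁻¹)
    free catalyst + coupling partner → spent catalyst + coupling partner (0.1127 M⁻¹ h⁻¹)
    starting material + coupling partner → target (0.01022 M⁻¹ h⁻¹)

Read back, the theta figure means a time constant of 14.0 h, beside the alpha 13.9 h. Carried to the delta flask, which starts with 0.500 M of target already present, the alpha constant gives 0.972 M at 8.9 h, where the delta reading is 0.972 M.

(Readings and results are calculated from invented constants.)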